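(Readings and results are calculated on assumed constants, noise included.)

A small charge of reagent, 1.80 M against 2.0 M of substrate, is where I start with cedar, the flask in question, in which the substrate is fed over 1.0 min and which has been followed up to 12.0 min.

| setting | cedar | flask |
|---|---|---|
| substrate | 2 M (fed, over 1.0 min) | 2.0 M (fed, over 1.0 min) |
| reagent | 1.8 M | 1.80 M |
| remark | the very flask that is asked about, followed so far; the fed solution adds 0.10 times the starting volume | the fed solution adds 0.10 times the starting volume |
| time |  | 25 min |

cedar run (percent of the substrate charged)

| time / min | substrate / % | mono adduct / % |
|---|---|---|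
| 1.00 | 41.6 | 13.5 |
| 1.50 | 17.6 | 12.4 |
| 3.00 | 2.7 | 6.7 |
| 5.00 | 2.3 | 4.9 |
| 8.00 | 2.3 | 5.1 |
| 12.0 | 1.8 | 4.2 |

(scatter of a reading: 0.5 percentage points)

- amounts are per litre of the starting volume; all of the dose is in the solution fed
- the numbers in the tables scatter by 0.5 percentage points (one standard deviation)
- steps under discussion: substrate + reagent -> mono adduct; reagent + mono adduct -> bis adduct; reagent + bis adduct -> triple product; reagent + triple product -> tetra adduct; substrate <-> dormant form

- the substrate standing at 25 min, as a percentage of the substrate charged
- the mono adduct standing at 25 min, as a percentage of the substrate charged
- the bis adduct standing at 25 min, as a percentage of the substrate charged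
- the triple product standing at 25 min, as a percentage of the substrate charged

The bench rule for a limiting reagent says that one reagent removes one substrate, so in cedar a ratio of 0.900 reagent per substrate should leave 10.0% of the substrate standing, like a tank that stops draining when the pump's stock is used. But cedar reads 1.8% of substrate at 12.0 min, and the rule's remainder over that reading is a ratio of 5.56, with a scatter of 0.5 percentage points, so the rule stops here, and the step to dormant form is the listed exit from substrate that uses no reagent.

I carry a reagent balance instead. Mono adduct holds one reagent and each later adduct at least two, so with 4.2% of mono adduct read in cedar, the later adducts together come to at most 42.9% of the substrate charged. Taking that ceiling, the substrate and the mono adduct away from the whole charge leaves 51.1%, and I call this the dormant floor, the least share of the substrate charged that this balance puts in dormant form at 12.0 min, a figure that carries the scatter of its readings. Since substrate and mono adduct read nearly level from 5.00 min on, I commit to about their last readings for 25 min.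

The forecast gives 1.7% of substrate and 3.5% of mono adduct, both lower than my values, with 8% of bis adduct and 14% of triple product, of which it says “These two are soft guesses”.

At 25 min cedar gives 2.16% of substrate, 4.35% of mono adduct, 16.7% of bis adduct and 12.6% of triple product.

    substrate + reagent → mono adduct (k = 0.0130 M⁻¹ s⁻¹)
    reagent + mono adduct → bis adduct (k = 0.0300 M⁻¹ s⁻¹)
    reagent + bis adduct → triple product (k = 0.0120 M⁻¹ s⁻¹)
    reagent + triple product → tetra adduct (k = 0.00620 M⁻¹ s⁻¹)
    substrate ⇌ dormant form (K = 28.0, k = 0.0210 s⁻¹)

Reagent in cedar stands at 0% of its own charge by then, and dormant form at 60.6%, above the floor of 51.1%. For the neighbour flask with 1.1 M of reagent, the same balance on its 2.54% of substrate and 5.96% of mono adduct gives a floor of 67.0%, and that flask holds 71.0% as dormant form.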